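**Retrosynthetic overview**

1. Labels (ring atoms in target SMILES order): C1 CH–O-tigloyl, C2 CH2, C3 CH–O-isovaleryl, C4 CMe2, C5 CH, C6 CH, C7 C=O, C8 =CH, C9 =C(CH3), C10 CH, C11 C(CH3). Ring A = C5–C10 (six-membered enone), ring B = C10-C11-C1-C2-C3-C4-C5 (seven-membered), cyclobutane = C5-C6-C11-C10.
2. Esters last: C1 tiglate by acylation; the C3 isovalerate and the C1 carbinol are made together by an Evans–Tishchenko reduction of a 3-hydroxy-1-ketone, which comes from conjugate borylation–oxidation of a ring B enone.
3. Key disconnection: cyclobutane bond C6–C11, both carbons α to a carbonyl (C7 and C1), by transannular oxidative coupling of the bis-enolate of a cis-fused ring A/ring B bis-enone; one enolate acts as an enolonium equivalent.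
4. Ring B by ring-closing metathesis (C2=C3); C7=O by allylic oxidation; C10–C11 by Johnson–Claisen rearrangement of a cis-cyclohexenol; ring A and C5 by an organocatalytic Michael–aldol annulation of 3,3-dimethylpent-4-enal with ethyl vinyl ketone.
5. Order of ring formation: ring A, then ring B, then the cyclobutane (which completes the bicyclo[3.1.1]heptenone). No protecting groups are used.

Assumption: the chiral catalysts of steps 1, 2 and 8 induce in the sense of their standard models (if a test run shows the opposite sense, the antipodal catalyst is used), and 3,3-dimethylpent-4-enal is bought (it is also one reduction away from the bulk ester methyl 3,3-dimethylpent-4-enoate).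

**Route**

Step 1
Reactants: 1 3,3-dimethylpent-4-enal; 2 pent-1-en-3-one
Product: 4 (R)-2-methyl-4-(2-methylbut-3-en-2-yl)cyclohex-2-en-1-one, via keto aldehyde 3 (not isolated)
Conditions: (S)-α,α-diphenylprolinol methyl ether (10 mol%), ethyl 3,4-dihydroxybenzoate (20 mol%), neat, 4 °C; then p-TsOH·H2O (20 mol%), toluene, 80 °C
Reagents that add atoms: none
Why: Enamine-mediated asymmetric Michael addition (the diarylmethyl group shields one enamine face and sets C5, S in 3 = R in 4) followed by acid-catalysed intramolecular aldol condensation of the ethyl ketone onto the aldehyde (Robinson-type annulation), the only cyclisation mode that gives a six-membered ring.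

Step 2
Reactants: 4 (R)-2-methyl-4-(2-methylbut-3-en-2-yl)cyclohex-2-en-1-one
Product: 5 (1S,4R)-2-methyl-4-(2-methylbut-3-en-2-yl)cyclohex-2-en-1-ol
Conditions: (R)-2-methyl-CBS-oxazaborolidine (20 mol%), catecholborane (1.5 equiv), toluene, −78 °C; aqueous NaOH work-up
Reagents that add atoms: none
Why: Corey–Bakshi–Shibata reduction, in which catalyst-controlled hydride delivery to one carbonyl face gives the (1S) carbinol with OH cis to the C4 substituent, while catecholborane leaves the alkenes alone at this temperature.

Step 3
Reactants: 5 (1S,4R)-2-methyl-4-(2-methylbut-3-en-2-yl)cyclohex-2-en-1-ol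
Product: 7 ethyl 2-[(1S,6R)-2-methyl-6-(2-methylbut-3-en-2-yl)cyclohex-2-en-1-yl]propanoate, via ketene acetal 6 (not isolated)
Conditions: triethyl orthopropionate (6 equiv), EtCO2H (10 mol%), xylenes, 140 °C, EtOH distilled off
Reagents that add atoms: triethyl orthopropionate CCC(OCC)(OCC)OCC
Why: Johnson–Claisen rearrangement, whose suprafacial [3,3] shift transfers the C8–O configuration to C10 so that the new C10–C11 bond is cis to the C5 substituent and the alkene moves to C8=C9; the C11 epimer ratio does not matter because C11 is enolised later.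

Step 4
Reactants: 7 ethyl 2-[(1S,6R)-2-methyl-6-(2-methylbut-3-en-2-yl)cyclohex-2-en-1-yl]propanoate
Product: 9 vinyl ketone 4-[(1S,6R)-2-methyl-6-(2-methylbut-3-en-2-yl)cyclohex-2-en-1-yl]pent-1-en-3-one, via Weinreb amide 8 (not isolated)
Conditions: MeNH(OMe)·HCl (1.6 equiv), i-PrMgCl (3.2 equiv), THF, −20 °C; then CH2=CHMgBr (3 equiv), −20 to 0 °C; inverse quench into cold 1 M HCl
Reagents that add atoms: N,O-dimethylhydroxylamine hydrochloride CNOC.Cl (atoms kept only in 8); vinylmagnesium bromide C=C[Mg]Br
Why: Weinreb ketone synthesis run in one flask, where the chelated tetrahedral intermediate stops over-addition of the vinyl Grignard reagent and the acidic inverse quench keeps the liberated amine from adding to the new enone; no stereocentre is touched.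

Step 5
Reactants: 9 vinyl ketone 4-[(1S,6R)-2-methyl-6-(2-methylbut-3-en-2-yl)cyclohex-2-en-1-yl]pent-1-en-3-one
Product: 10 cis-fused bicyclic enone (ring B cyclohept-2-enone, ring A cyclohexene C8=C9; 5R,10S)
Conditions: second-generation Grubbs catalyst (5 mol%), toluene, 0.005 M, 80 °C, argon sparge
Reagents that add atoms: none
Why: Ring-closing metathesis of the vinyl ketone onto the neopentyl vinyl group gives the seven-membered (Z)-enone because both chains sit cis on ring A, and the trisubstituted ring alkene is a spectator.

Step 6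
Reactants: 10 cis-fused bicyclic enone
Product: 12 cis-fused bis-enone (ring A 3-methylcyclohex-2-enone C7=O, ring B cyclohept-2-enone C1=O; 5R,10S), via allyl peroxide 11 (not isolated)
Conditions: Rh2(caprolactamate)4 (1 mol%), t-BuOOH (70% aq, 5 equiv), K2CO3 (0.5 equiv), CH2Cl2, rt
Reagents that add atoms: tert-butyl hydroperoxide CC(C)(C)OO
Why: Kharasch-type allylic oxidation, in which t-BuOO• abstracts hydrogen from the least hindered allylic CH2 (C7) and the mixed peroxide collapses to the conjugated enone; the tertiary C10–H is shielded by two branched neighbours, so C5 and C10 are kept.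

Step 7
Reactants: 12 cis-fused bis-enone
Product: 14 tricyclic bis-enone (5S,6R,10R,11R), via dilithium bis-dienolate 13 (not isolated)
Conditions: LiN(i-Pr)2 (2.3 equiv), THF, −78 to −40 °C; then CuCl2 (2.4 equiv) in DMF, −78 to 0 °C, 0.01 M
Reagents that add atoms: none
Why: Proposed new method: both enones can only be deprotonated at their α′ carbons (C6 and C11; the γ-carbon of ring B is quaternary), so the base gives one defined bis-dienolate 13 in which the cis ring fusion holds the two nucleophilic carbons eclipsed across C5–C10 at about 3 Å; one-electron oxidation by divalent copper (or reductive elimination from a copper bis-enolate) turns one enolate into an α-keto radical/enolonium equivalent that is captured by the other (4-exo), a second oxidation gives the 1,4-diketone, and the tether dictates both new centres (C1 anti and CH3 syn to the enone bridge); the closest known reaction types are the CuCl2-, Cu(OTf)2- or I2-mediated intramolecular oxidative coupling of 1,6-dicarbonyl bis-enolates to 1,2-diacylcyclobutanes, iron- or copper-mediated intramolecular enolate heterocoupling, and enolate-alkylation closures of bicyclo[3.1.1]heptan-2-ones.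

Step 8
Reactants: 14 tricyclic bis-enone
Product: 16 (3R)-3-hydroxy-1-ketone, via boryl ketone 15 (not isolated)
Conditions: CuCl (5 mol%), NaOt-Bu (10 mol%), (R)-Tol-BINAP (6 mol%), B2pin2 (1.2 equiv), MeOH (2 equiv), THF, rt; then 30% H2O2, pH 7 phosphate buffer, 0 °C
Reagents that add atoms: bis(pinacolato)diboron CC1(C)OB(OC1(C)C)B1OC(C)(C)C(C)(C)O1 (atoms kept only in 15); hydrogen peroxide OO
Why: Ligand-controlled copper–boryl conjugate addition (β-borylation) occurs only at the disubstituted ring B enone because the ring A enone is β,β-disubstituted at a bridgehead; the chiral bisphosphine directs boron to the C10-side face of C3 and stereoretentive C–B oxidation gives the (3R) alcohol.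

Step 9
Reactants: 16 (3R)-3-hydroxy-1-ketone
Product: 17 (1R,3R)-1-hydroxy-3-isovalerate
Conditions: SmI2 (0.3 equiv, 0.1 M in THF), 3-methylbutanal (6 equiv), THF, −10 °C, dark
Reagents that add atoms: 3-methylbutanal CC(C)CC=O
Why: Evans–Tishchenko reduction, in which the samarium-bound hemiacetal of the C3 alkoxide and the aldehyde delivers hydride to C1 from the face of the C3 oxygen, giving the 1,3-anti (trans) carbinol (1R) and placing the isovaleryl group on the C3 oxygen in the same event.

Step 10
Reactants: 17 (1R,3R)-1-hydroxy-3-isovalerate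
Product: 18 CNP0194415.1
Conditions: tiglic anhydride (3 equiv), DMAP (1 equiv), Et3N (3 equiv), toluene, 40 °C
Reagents that add atoms: tiglic anhydride C/C=C(\C)C(=O)OC(=O)/C(C)=C/C
Why: DMAP-catalysed acyl transfer (Steglich-type acylation) to the remaining neopentyl secondary alcohol with the preformed (E)-anhydride keeps the tiglate geometry, and the trans-1,3 arrangement disfavours isovaleryl migration.

**Compound list**

1 | 3,3-dimethylpent-4-enal | O=CCC(C)(C)C=C | starting material
2 | pent-1-en-3-one (ethyl vinyl ketone) | CCC(=O)C=C | starting material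
3 | (S)-2-(2-methylbut-3-en-2-yl)-5-oxoheptanal (not isolated) | C=CC(C)(C)[C@@H](C=O)CCC(=O)CC | intermediate
4 | (R)-2-methyl-4-(2-methylbut-3-en-2-yl)cyclohex-2-en-1-one | C=CC(C)(C)[C@@H]1CCC(=O)C(C)=C1 | intermediate
5 | (1S,4R)-2-methyl-4-(2-methylbut-3-en-2-yl)cyclohex-2-en-1-ol (OH cis to the C4 substituent) | C=CC(C)(C)[C@@H]1CC[C@H](O)C(C)=C1 | intermediate
6 | 1-ethoxyprop-1-enyl ether of 5 (mixed ketene acetal, not isolated) | C=CC(C)(C)[C@@H]1CC[C@H](OC(OCC)=CC)C(C)=C1 | intermediate
7 | ethyl 2-[(1S,6R)-2-methyl-6-(2-methylbut-3-en-2-yl)cyclohex-2-en-1-yl]propanoate (ring substituents cis; propanoate C2 epimers) | C=CC(C)(C)[C@@H]1CCC=C(C)[C@@H]1C(C)C(=O)OCC | intermediate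
8 | N-methoxy-N-methyl amide corresponding to 7 (not isolated) | C=CC(C)(C)[C@@H]1CCC=C(C)[C@@H]1C(C)C(=O)N(C)OC | intermediate
9 | 4-[(1S,6R)-2-methyl-6-(2-methylbut-3-en-2-yl)cyclohex-2-en-1-yl]pent-1-en-3-one (C4 epimers) | C=CC(C)(C)[C@@H]1CCC=C(C)[C@@H]1C(C)C(=O)C=C | intermediate
10 | cis-fused bicyclo[5.4.0] enone: ring B C1=O, C2=C3, CMe2 at C4, CH(CH3) at C11; ring A C8=C9(CH3); 5R,10S, H5/H10 cis, C11 epimers | O=C1C=CC(C)(C)[C@@H]2CCC=C(C)[C@@H]2C1C | intermediate
11 | C7 tert-butylperoxy derivative of 10 (not isolated) | O=C1C=CC(C)(C)[C@@H]2CC(OOC(C)(C)C)C=C(C)[C@@H]2C1C | intermediate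
12 | cis-fused bis-enone: as 10 with C7=O conjugated to C8=C9; 5R,10S, C11 epimers | O=C1C=CC(C)(C)[C@@H]2CC(=O)C=C(C)[C@@H]2C1C | intermediate
13 | dilithium bis-dienolate of 12 (C1-O/C1=C11 and C7-O/C6=C7; not isolated) | [Li+].[Li+].[O-]C=1C=CC(C)(C)[C@@H]2C=C([O-])C=C(C)[C@@H]2C=1C | intermediate
14 | tricyclic bis-enone with C6–C11 bond (longipinane skeleton; 5S,6R,10R,11R; C1=O/C2=C3 and C7=O/C8=C9) | O=C1C=CC(C)(C)[C@@H]2[C@H]3C(=O)C=C(C)[C@@H]2[C@]31C | intermediate
15 | (3R)-3-(pinacolboryl)-1-ketone derived from 14 (not isolated) | O=C1C[C@@H](B2OC(C)(C)C(C)(C)O2)C(C)(C)[C@@H]3[C@H]4C(=O)C=C(C)[C@@H]3[C@]41C | intermediate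
16 | (3R,5S,6R,10R,11R)-3-hydroxy-1,7-diketone (ring A enone intact) | O=C1C[C@@H](O)C(C)(C)[C@@H]2[C@H]3C(=O)C=C(C)[C@@H]2[C@]31C | intermediate
17 | (1R,3R,5S,6R,10R,11R)-1-hydroxy-3-(3-methylbutanoyloxy) enone (C1-OH trans to C3-O) | O[C@@H]1C[C@@H](OC(=O)CC(C)C)C(C)(C)[C@@H]2[C@H]3C(=O)C=C(C)[C@@H]2[C@]31C | intermediate
18 | CNP0194415.1: C1 (E)-2-methylbut-2-enoate, C3 3-methylbutanoate of the tricyclic enone (1R,3R,5S,6R,10R,11R) | C/C=C(\C)C(=O)O[C@@H]1C[C@@H](OC(=O)CC(C)C)C(C)(C)[C@@H]2[C@H]3C(=O)C=C(C)[C@@H]2[C@]31C | target

**Step count and risks**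

Total step count: 10. Longest linear sequence: 10 steps (fully linear from 1 and 2).

The three steps most likely to fail:

Step 7, the transannular oxidative coupling, carries the highest risk (strained four-membered ring, possible intermolecular or O–C coupling). The fallback sets out from 12: the same double α′-deprotonation is trapped with TMSCl and the bis(trimethylsilyl) dienol ether F1 is isolated. F1 is then oxidised with (NH4)2Ce(NO3)6 and NaHCO3 in MeCN/EtCN at −30 °C. Here the electron-rich tetrasubstituted enol silane is oxidised to a radical cation that is captured by the second enol silane, so the bond forms by neutral single-electron enol-silane coupling instead of anionic copper-mediated coupling. Loss of both silyl groups returns to the route at 14.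

Step 6, the allylic oxidation, may give mixtures from attack at C10–H or the C9 methyl. The fallback sets out from 10: m-CPBA epoxidises only the electron-rich C8=C9 alkene to the epoxide F2. PhSeNa opens F2 at the secondary C8 to give the β-hydroxy selenide F3. H2O2 converts F3 to the selenoxide F4, whose syn-elimination (only C7 carries a usable hydrogen) gives the tertiary allylic alcohol F5. Pyridinium chlorochromate then effects the oxidative 1,3-transposition of F5 and the route is rejoined at 12.

Step 8, the facial selectivity at C3, is uncertain because the two faces of the ring B enone differ only remotely. The fallback sets out from 14: reagent-controlled nucleophilic epoxidation (La(O-i-Pr)3, the BINOL enantiomer chosen for the required C3 configuration, Ph3As=O, cumene hydroperoxide) gives the 2,3-epoxy ketone F6. Reductive cleavage of its Cα–O bond with Na[PhSeB(OEt)3] (from (PhSe)2 and NaBH4, AcOH, EtOH, 0 °C) gives the β-hydroxy ketone and the route is rejoined at 16.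

**Further compounds**

F1 | step 7 | bis(trimethylsilyl) dienol ether of 12 | C[Si](C)(C)OC=1C=CC(C)(C)[C@@H]2C=C(O[Si](C)(C)C)C=C(C)[C@@H]2C=1C
F2 | step 6 | 8,9-epoxide of 10 (epoxide face not controlled) | O=C1C=CC(C)(C)[C@@H]2CCC3OC3(C)[C@@H]2C1C
F3 | step 6 | 9-hydroxy-8-phenylselanyl derivative of 10 | O=C1C=CC(C)(C)[C@@H]2CCC([Se]c3ccccc3)C(C)(O)[C@@H]2C1C
F4 | step 6 | selenoxide of F3 (not isolated) | O=C1C=CC(C)(C)[C@@H]2CCC([Se](=O)c3ccccc3)C(C)(O)[C@@H]2C1C
F5 | step 6 | tertiary allylic alcohol (C9-OH, C7=C8) | O=C1C=CC(C)(C)[C@@H]2CC=CC(C)(O)[C@@H]2C1C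
F6 | step 8 | 2,3-epoxy ketone of 14 (epoxide oxygen on the C10-side face) | O=C1[C@H]2O[C@H]2C(C)(C)[C@@H]3[C@H]4C(=O)C=C(C)[C@@H]3[C@]41C
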